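The quinone ring (C1, C2, C3, C4, C4a, C8a) of the 2‑hydroxy‑1,4‑naphthoquinone is disconnected by a Dötz benzannulation. A phenyl(methoxy)carbene chromium complex, one CO ligand and an alkynyl pinacol boronate carrying the gem‑dimethyl chain combine in one operation. The carbene carbon (C4) bonds to the alkyl‑bearing alkyne carbon (C3), CO becomes C1, and C1 closes onto the free ortho carbon (C8a) of the unsubstituted benzo ring. Boron marks C2 as the future hydroxyl carbon, so the fully substituted C2/C3 edge of the quinone is read directly from the alkyne. Oxidative work‑up, esterification with an (S)‑linalool‑derived acid and C–B oxidation complete the target.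

Key step: step 5

Assumption: (S)‑(+)‑linalool (coriandrol) of high enantiomeric purity and 2,2‑dimethylpent‑4‑ynoic acid are taken as purchasable; the single stereocenter of the target (S) is carried unchanged from the linalool.

Step 1
Reactants: 1 chromium hexacarbonyl, Cr(CO)6; 2 phenyllithium
Product: 4 pentacarbonyl[methoxy(phenyl)carbene]chromium, via lithium benzoylpentacarbonylchromate 3 (not isolated)
Conditions: Et2O, 0 °C to rt; then Me3OBF4, CH2Cl2/H2O, 0 °C
Reagents that add atoms: trimethyloxonium tetrafluoroborate, C[O+](C)C.F[B-](F)(F)F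
Why: Fischer carbene synthesis, in which phenyllithium adds to a CO ligand to give the acylchromate and the hard oxonium salt methylates its oxygen.

Step 2
Reactants: 5 2,2‑dimethylpent‑4‑ynoic acid
Product: 6 2,2‑dimethylpent‑4‑yn‑1‑ol
Conditions: LiAlH4, THF, 0 °C to rt; aqueous work‑up
Reagents that add atoms: none
Why: LiAlH4 reduction of a carboxylic acid to the primary alcohol, with the isolated terminal alkyne inert to hydride at this temperature.

Step 3
Reactants: 6 2,2‑dimethylpent‑4‑yn‑1‑ol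
Product: 7 1‑{[(2,2‑dimethylpent‑4‑yn‑1‑yl)oxy]methyl}‑4‑methoxybenzene
Conditions: NaH, PMBCl, nBu4NI (cat.), THF/DMF, 0 °C to rt
Reagents that add atoms: 4‑methoxybenzyl chloride, COc1ccc(CCl)cc1
Why: Williamson etherification, in which the alkoxide (formed in preference to the acetylide) is benzylated.

Step 4
Reactants: 7 1‑{[(2,2‑dimethylpent‑4‑yn‑1‑yl)oxy]methyl}‑4‑methoxybenzene
Product: 10 2‑{5‑[(4‑methoxybenzyl)oxy]‑4,4‑dimethylpent‑1‑yn‑1‑yl}‑4,4,5,5‑tetramethyl‑1,3,2‑dioxaborolane, via lithium acetylide 8 (not isolated), via lithium alkynylborate 9 (not isolated)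
Conditions: nBuLi, THF, −78 °C; iPrOBpin, −78 °C; then HCl in Et2O, −78 °C to rt
Reagents that add atoms: 2‑isopropoxy‑4,4,5,5‑tetramethyl‑1,3,2‑dioxaborolane, CC(C)OB1OC(C)(C)C(C)(C)O1
Why: Standard alkynylboronate synthesis, in which the lithium acetylide adds to the borate ester and anhydrous HCl collapses the ate complex with loss of isopropanol.

Step 5
Reactants: 4 pentacarbonyl[methoxy(phenyl)carbene]chromium; 10 2‑{5‑[(4‑methoxybenzyl)oxy]‑4,4‑dimethylpent‑1‑yn‑1‑yl}‑4,4,5,5‑tetramethyl‑1,3,2‑dioxaborolane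
Product: 13 2‑(3‑hydroxy‑2,2‑dimethylpropyl)‑3‑(4,4,5,5‑tetramethyl‑1,3,2‑dioxaborolan‑2‑yl)naphthalene‑1,4‑dione, via chromium‑bound naphthol boronate 11 (not isolated), via PMB‑protected quinone boronate 12 (not isolated)
Conditions: THF, argon, 45 °C; then (NH4)2Ce(NO3)6 (excess), MeCN/H2O, 0 °C to rt
Reagents that add atoms: water, O
Why: Dötz benzannulation (formal [3+2+1] of carbene carbon, alkyne and CO), a reaction type established for alkynyl pinacol boronates: loss of one CO from 4 and insertion of the alkyne into Cr=C joins the carbene carbon (target C4) to the alkyl‑bearing alkyne carbon (C3), and CO insertion then gives a chromium‑bound dienylketene whose ketene carbon (C1) is attached to the boron‑bearing carbon (C2). The quinone ring is closed by a thermal disrotatory 6π‑electrocyclization of this dienylketene onto an ortho carbon of the phenyl group (C1–C8a), and tautomerization gives the naphthol complex 11. No stereocenter is formed. The step needs alkyne insertion with boron next to the CO‑derived carbon and benzannulation in preference to cyclopentannulation; the bulky π‑acceptor Bpin group prefers the new carbene carbon, the aryl(methoxy)carbene in THF favours CO insertion, and because the benzo ring is unsubstituted either insertion sense ends in the same quinone after oxidation. Excess (NH4)2Ce(NO3)6 then strips chromium, oxidizes the 4‑methoxy‑1‑naphthol to the 1,4‑quinone (C4 oxygen from water, methanol lost) and cleaves the PMB ether, while the C–B bond is kept.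

Step 6
Reactants: 14 (S)‑(+)‑linalool, (3S)‑3,7‑dimethylocta‑1,6‑dien‑3‑ol
Product: 15 (2E,6S)‑6‑hydroxy‑2,6‑dimethylocta‑2,7‑dienal
Conditions: SeO2, 1,4‑dioxane/EtOH, 80 °C
Reagents that add atoms: selenium dioxide, O=[Se]=O
Why: Riley allylic oxidation, in which ene reaction at the trisubstituted alkene and [2,3]‑sigmatropic shift oxidize the (E)‑methyl group selectively to the (E)‑enal, while the (S) stereocenter comes from 14 and is not touched.

Step 7
Reactants: 15 (2E,6S)‑6‑hydroxy‑2,6‑dimethylocta‑2,7‑dienal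
Product: 16 (2E,6S)‑6‑hydroxy‑2,6‑dimethylocta‑2,7‑dienoic acid
Conditions: NaClO2, NaH2PO4, 2‑methyl‑2‑butene, tBuOH/H2O, rt
Reagents that add atoms: sodium chlorite, [Na+].[O-]Cl=O
Why: Pinnick oxidation of the enal to the acid, in which 2‑methyl‑2‑butene scavenges HOCl so that the alkenes, the tertiary allylic alcohol and the E geometry are kept.

Step 8
Reactants: 13 2‑(3‑hydroxy‑2,2‑dimethylpropyl)‑3‑(4,4,5,5‑tetramethyl‑1,3,2‑dioxaborolan‑2‑yl)naphthalene‑1,4‑dione; 16 (2E,6S)‑6‑hydroxy‑2,6‑dimethylocta‑2,7‑dienoic acid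
Product: 17 3‑[1,4‑dioxo‑3‑(4,4,5,5‑tetramethyl‑1,3,2‑dioxaborolan‑2‑yl)‑1,4‑dihydronaphthalen‑2‑yl]‑2,2‑dimethylpropyl (2E,6S)‑6‑hydroxy‑2,6‑dimethylocta‑2,7‑dienoate
Conditions: DCC, 4‑(dimethylamino)pyridine (cat.), CH2Cl2, 0 °C to rt
Reagents that add atoms: none
Why: Steglich esterification, in which the primary neopentyl alcohol of 13 is acylated through the acylpyridinium ion while the hindered tertiary alcohol of 16 should not compete.

Step 9
Reactants: 17 3‑[1,4‑dioxo‑3‑(4,4,5,5‑tetramethyl‑1,3,2‑dioxaborolan‑2‑yl)‑1,4‑dihydronaphthalen‑2‑yl]‑2,2‑dimethylpropyl (2E,6S)‑6‑hydroxy‑2,6‑dimethylocta‑2,7‑dienoate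
Product: 18 3‑(3‑hydroxy‑1,4‑dioxo‑1,4‑dihydronaphthalen‑2‑yl)‑2,2‑dimethylpropyl (2E,6S)‑6‑hydroxy‑2,6‑dimethylocta‑2,7‑dienoate
Conditions: NaBO3·4H2O, THF/H2O, 0 °C to rt; acidic work‑up
Reagents that add atoms: sodium perborate, O[B-]1(O)OO[B-](O)(O)OO1.[Na+].[Na+]
Why: Oxidation of the C–B bond, in which peroxide adds to boron, the quinone carbon migrates from boron to oxygen and hydrolysis of the borate gives the 2‑hydroxyquinone, under conditions mild enough to spare the alkenes, the ester and the tertiary alcohol.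

Compound list
1 | chromium hexacarbonyl, Cr(CO)6 | O=C=[Cr](=C=O)(=C=O)(=C=O)(=C=O)=C=O | starting material
2 | phenyllithium | [Li]c1ccccc1 | starting material
3 | lithium benzoylpentacarbonylchromate, (CO)5Cr=C(OLi)Ph | [Li+].[O-]C(c1ccccc1)=[Cr](=C=O)(=C=O)(=C=O)(=C=O)=C=O | intermediate
4 | pentacarbonyl[methoxy(phenyl)carbene]chromium, (CO)5Cr=C(OMe)Ph | COC(c1ccccc1)=[Cr](=C=O)(=C=O)(=C=O)(=C=O)=C=O | intermediate
5 | 2,2‑dimethylpent‑4‑ynoic acid | C#CCC(C)(C)C(=O)O | starting material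
6 | 2,2‑dimethylpent‑4‑yn‑1‑ol | C#CCC(C)(C)CO | intermediate
7 | 1‑{[(2,2‑dimethylpent‑4‑yn‑1‑yl)oxy]methyl}‑4‑methoxybenzene (PMB ether of 6) | C#CCC(C)(C)COCc1ccc(OC)cc1 | intermediate
8 | lithium acetylide of 7 | [Li]C#CCC(C)(C)COCc1ccc(OC)cc1 | intermediate
9 | lithium alkynyl(isopropoxy)(pinacolato)borate from 8 | [Li+].CC(C)O[B-]1(C#CCC(C)(C)COCc2ccc(OC)cc2)OC(C)(C)C(C)(C)O1 | intermediate
10 | 2‑{5‑[(4‑methoxybenzyl)oxy]‑4,4‑dimethylpent‑1‑yn‑1‑yl}‑4,4,5,5‑tetramethyl‑1,3,2‑dioxaborolane | COc1ccc(COCC(C)(C)CC#CB2OC(C)(C)C(C)(C)O2)cc1 | intermediate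
11 | tricarbonyl{η6‑4‑methoxy‑3‑[3‑(4‑methoxybenzyloxy)‑2,2‑dimethylpropyl]‑2‑(4,4,5,5‑tetramethyl‑1,3,2‑dioxaborolan‑2‑yl)naphthalen‑1‑ol}chromium (η6 bonding written as a dot) | COc1c(CC(C)(C)COCc2ccc(OC)cc2)c(B2OC(C)(C)C(C)(C)O2)c(O)c2ccccc12.O=C=[Cr](=C=O)=C=O | intermediate
12 | 2‑[3‑(4‑methoxybenzyloxy)‑2,2‑dimethylpropyl]‑3‑(4,4,5,5‑tetramethyl‑1,3,2‑dioxaborolan‑2‑yl)naphthalene‑1,4‑dione | COc1ccc(COCC(C)(C)CC2=C(B3OC(C)(C)C(C)(C)O3)C(=O)c3ccccc3C2=O)cc1 | intermediate
13 | 2‑(3‑hydroxy‑2,2‑dimethylpropyl)‑3‑(4,4,5,5‑tetramethyl‑1,3,2‑dioxaborolan‑2‑yl)naphthalene‑1,4‑dione | CC(C)(CO)CC1=C(B2OC(C)(C)C(C)(C)O2)C(=O)c2ccccc2C1=O | intermediate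
14 | (S)‑(+)‑linalool, (3S)‑3,7‑dimethylocta‑1,6‑dien‑3‑ol | C=C[C@@](C)(O)CCC=C(C)C | starting material
15 | (2E,6S)‑6‑hydroxy‑2,6‑dimethylocta‑2,7‑dienal | C=C[C@@](C)(O)CC/C=C(\C)C=O | intermediate
16 | (2E,6S)‑6‑hydroxy‑2,6‑dimethylocta‑2,7‑dienoic acid | C=C[C@@](C)(O)CC/C=C(\C)C(=O)O | intermediate
17 | 3‑[1,4‑dioxo‑3‑(4,4,5,5‑tetramethyl‑1,3,2‑dioxaborolan‑2‑yl)‑1,4‑dihydronaphthalen‑2‑yl]‑2,2‑dimethylpropyl (2E,6S)‑6‑hydroxy‑2,6‑dimethylocta‑2,7‑dienoate | C=C[C@@](C)(O)CC/C=C(\C)C(=O)OCC(C)(C)CC1=C(B2OC(C)(C)C(C)(C)O2)C(=O)c2ccccc2C1=O | intermediate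
18 | 3‑(3‑hydroxy‑1,4‑dioxo‑1,4‑dihydronaphthalen‑2‑yl)‑2,2‑dimethylpropyl (2E,6S)‑6‑hydroxy‑2,6‑dimethylocta‑2,7‑dienoate | C=C[C@@](C)(O)CC/C=C(\C)C(=O)OCC(C)(C)CC1=C(O)C(=O)c2ccccc2C1=O | target

Total step count: 9. Longest linear sequence: 6 steps (steps 2, 3, 4, 5, 8, 9; 5 → 6 → 7 → 10 → 13 → 17 → 18).

Steps most likely to fail

Step 5. Alkyne insertion may stall or divert to cyclopentannulation or cyclobutenone formation, the C–B bond may be lost by protodeboronation during the annulation or the acidic oxidative work‑up, and PMB cleavage may lag behind quinone formation. The fallback gives up the benzannulation and alkylates a preformed hydroxyquinone. It sets out from acid 16 together with purchased 2‑hydroxy‑1,4‑naphthoquinone and 3‑hydroxy‑2,2‑dimethylpropanal, which replace 4 and 10. L‑Proline‑catalysed Knoevenagel condensation of the two purchased compounds in CH2Cl2 should give 3‑(3‑hydroxy‑2,2‑dimethylpropylidene)naphthalene‑1,2,4(3H)‑trione F1 (not isolated). Diethyl 2,6‑dimethyl‑1,4‑dihydropyridine‑3,5‑dicarboxylate (Hantzsch ester) reduces it in the same flask by conjugate hydride transfer to 2‑hydroxy‑3‑(3‑hydroxy‑2,2‑dimethylpropyl)naphthalene‑1,4‑dione F2. DCC/4‑(dimethylamino)pyridine esterification of the primary alcohol of F2 with 16 comes back to the route at target 18.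

Step 8. Slow acylation of the hindered neopentyl alcohol may let the O‑acylisourea rearrange to the N‑acylurea, and the nucleophilic catalyst may trigger protodeboronation of the quinone boronate or oxa‑Michael cyclization of the hydroxy enoate. The fallback uses a protected acid chloride and sets out from 16 and 13. Double silylation of 16 (Et3SiCl, imidazole, DMF) should give triethylsilyl (2E,6S)‑2,6‑dimethyl‑6‑(triethylsilyloxy)octa‑2,7‑dienoate F3. Oxalyl chloride with catalytic DMF in CH2Cl2 converts the silyl ester directly into (2E,6S)‑2,6‑dimethyl‑6‑(triethylsilyloxy)octa‑2,7‑dienoyl chloride F4. F4 acylates alcohol 13 with pyridine as the only base to give 3‑[1,4‑dioxo‑3‑(4,4,5,5‑tetramethyl‑1,3,2‑dioxaborolan‑2‑yl)‑1,4‑dihydronaphthalen‑2‑yl]‑2,2‑dimethylpropyl (2E,6S)‑2,6‑dimethyl‑6‑(triethylsilyloxy)octa‑2,7‑dienoate F5. AcOH/THF/H2O removes the tertiary silyl ether and comes back to the route at 17.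

Step 6. Incomplete oxidation and over‑oxidation may give alcohol/aldehyde/acid mixtures, acid‑promoted ionization of the tertiary allylic alcohol may cause transposition or erosion of the stereocenter, and the hydroxy enal may cyclize to tetrahydrofurans. The fallback builds the enoate by olefination instead of C–H oxidation and sets out from 14. Chemoselective ozonolysis of the electron‑rich trisubstituted alkene (O3, CH2Cl2/MeOH, −78 °C, dye indicator; Me2S) should give (4S)‑4‑hydroxy‑4‑methylhex‑5‑enal F6, in equilibrium with its lactol. Wittig olefination with the stabilized ylide ethyl 2‑(triphenylphosphoranylidene)propanoate (toluene, 80 °C) should give E‑selectively ethyl (2E,6S)‑6‑hydroxy‑2,6‑dimethylocta‑2,7‑dienoate F7. LiOH in THF/H2O hydrolyses F7 and comes back to the route at acid 16.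

Further compounds
F1 | step 5 | 3‑(3‑hydroxy‑2,2‑dimethylpropylidene)naphthalene‑1,2,4(3H)‑trione | O=C1C(=O)c2ccccc2C(=O)C1=CC(C)(C)CO
F2 | step 5 | 2‑hydroxy‑3‑(3‑hydroxy‑2,2‑dimethylpropyl)naphthalene‑1,4‑dione | CC(C)(CO)CC1=C(O)C(=O)c2ccccc2C1=O
F3 | step 8 | triethylsilyl (2E,6S)‑2,6‑dimethyl‑6‑(triethylsilyloxy)octa‑2,7‑dienoate | C=C[C@@](C)(O[Si](CC)(CC)CC)CC/C=C(\C)C(=O)O[Si](CC)(CC)CC
F4 | step 8 | (2E,6S)‑2,6‑dimethyl‑6‑(triethylsilyloxy)octa‑2,7‑dienoyl chloride | C=C[C@@](C)(O[Si](CC)(CC)CC)CC/C=C(\C)C(Cl)=O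
F5 | step 8 | 3‑[1,4‑dioxo‑3‑(4,4,5,5‑tetramethyl‑1,3,2‑dioxaborolan‑2‑yl)‑1,4‑dihydronaphthalen‑2‑yl]‑2,2‑dimethylpropyl (2E,6S)‑2,6‑dimethyl‑6‑(triethylsilyloxy)octa‑2,7‑dienoate | C=C[C@@](C)(O[Si](CC)(CC)CC)CC/C=C(\C)C(=O)OCC(C)(C)CC1=C(B2OC(C)(C)C(C)(C)O2)C(=O)c2ccccc2C1=O
F6 | step 6 | (4S)‑4‑hydroxy‑4‑methylhex‑5‑enal | C=C[C@@](C)(O)CCC=O
F7 | step 6 | ethyl (2E,6S)‑6‑hydroxy‑2,6‑dimethylocta‑2,7‑dienoate | C=C[C@@](C)(O)CC/C=C(\C)C(=O)OCC
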